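**Retrosynthetic overview**

1. Target 24 ⇐ oxidation of alcohol 23 ⇐ desilylation and acetate-for-chloride exchange ⇐ chloromethyl enal 21 ⇐ ClCH2Li addition and allylic transposition on the isopropoxymethylene ketone 19.
2. The five-membered ring is formed last (step 10): a Lewis-acid 1,2-acyl shift contracts the 2,3-epoxycyclohexanone 17 to the 2-formylcyclopentanone 18.
3. 17 ⇐ enone 16 ⇐ Stork–Danheiser transposition of vinylogous ester 14. The six-membered ring is bought as cyclohexane-1,3-dione and is the only ring present before the contraction.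
4. Side chain: B-alkyl Suzuki coupling of the vinyl group of 12 with the (E)-alkenyl iodide 5 (alkyne carboalumination).
5. Both stereocentres: one allylic alkylation of the α′-enolate of 10 with carbonate 8, catalysed by [Ir(cod)Cl]2/phosphoramidite.

Assumption: all compounds marked "starting material" are catalogue chemicals, and but-2-ene-1,4-diol is bought as the pure E isomer.

**Route**

Step 1
Reactants: 1 5-bromo-2-methylpent-2-ene; 2 lithium acetylide–ethylenediamine complex
Product: 3 6-methylhept-5-en-1-yne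
Conditions: DMSO, 0 → 25 °C
Reagents that add atoms: none
Why: SN2 alkylation of an acetylide by a primary homoallylic bromide, with no stereocentre involved.

Step 2
Reactants: 3 6-methylhept-5-en-1-yne
Product: 5 (1E)-1-iodo-2,6-dimethylhepta-1,5-diene, via alkenylalane 4 (not isolated)
Conditions: Me3Al, Cp2ZrCl2 (0.25 equiv), CH2Cl2, 0 → 25 °C; then I2, THF, −30 → 0 °C
Reagents that add atoms: trimethylaluminium, C[Al](C)C; iodine, II
Why: Negishi carboalumination adds methyl and aluminium syn across the terminal alkyne, and iodinolysis with retention gives the E trisubstituted alkenyl iodide.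

Step 3
Reactants: 6 (2E)-but-2-ene-1,4-diol
Product: 7 (2E)-4-[(tert-butyldiphenylsilyl)oxy]but-2-en-1-ol
Conditions: NaH (1.0 equiv), THF, 0 °C; then t-BuPh2SiCl (1.0 equiv), 0 → 25 °C
Reagents that add atoms: tert-butyl(chloro)diphenylsilane, CC(C)(C)[Si](Cl)(c1ccccc1)c1ccccc1
Why: Monosilylation of a symmetrical diol through its sparingly soluble monosodium alkoxide (Williamson-type O-silylation).

Step 4
Reactants: 7 (2E)-4-[(tert-butyldiphenylsilyl)oxy]but-2-en-1-ol
Product: 8 (2E)-4-[(tert-butyldiphenylsilyl)oxy]but-2-en-1-yl methyl carbonate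
Conditions: ClCO2Me, pyridine, CH2Cl2, 0 °C
Reagents that add atoms: methyl chloroformate, COC(Cl)=O
Why: Acylation of the primary allylic alcohol gives the carbonate leaving group needed for allylic substitution.

Step 5
Reactants: 9 cyclohexane-1,3-dione
Product: 10 3-ethoxycyclohex-2-en-1-one
Conditions: EtOH, p-TsOH (cat.), toluene, 110 °C, Dean–Stark
Reagents that add atoms: ethanol, CCO
Why: Acid-catalysed enol etherification protects the dione as its vinylogous ester and leaves one carbonyl for regioselective α′-enolisation.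

Step 6
Reactants: 10 3-ethoxycyclohex-2-en-1-one; 8 (2E)-4-[(tert-butyldiphenylsilyl)oxy]but-2-en-1-yl methyl carbonate
Product: 12 (6R)-6-[(2S)-1-[(tert-butyldiphenylsilyl)oxy]but-3-en-2-yl]-3-ethoxycyclohex-2-en-1-one, via lithium enolate 11 (not isolated)
Conditions: LiN(SiMe3)2, THF, −78 °C; then 8, [Ir(cod)Cl]2 (2 mol %), BINOL-derived N,N-bis(1-phenylethyl)phosphoramidite (4 mol %, pre-activated with n-PrNH2), LiCl, THF, −40 → 0 °C
Reagents that add atoms: none
Why: Proposed new method: asymmetric allylic alkylation with [Ir(cod)Cl]2/phosphoramidite applied to the α′-lithium enolate of a vinylogous ester, forming the C6–C2′ bond and both stereocentres at once; the catalyst ionises 8 to an allyl complex that is attacked anti to the metal at its substituted terminus (branched product, ligand enantiomer chosen to give 2′S), and the chiral allyl complex differentiates the two faces of the ring-locked E-enolate in an open transition state, expected to give 6R (a C6 epimer would be separable and re-equilibrated through the enolate, since only C6 is acidic); the closest known reaction type is the Hartwig-type allylation of ketone enolates with this catalyst class (a Tsuji–Trost-type substitution giving branched products).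

Step 7
Reactants: 12 (6R)-6-[(2S)-1-[(tert-butyldiphenylsilyl)oxy]but-3-en-2-yl]-3-ethoxycyclohex-2-en-1-one; 5 (1E)-1-iodo-2,6-dimethylhepta-1,5-diene
Product: 14 (6R)-6-[(2S,5E)-1-[(tert-butyldiphenylsilyl)oxy]-6,10-dimethylundeca-5,9-dien-2-yl]-3-ethoxycyclohex-2-en-1-one, via alkylborane 13 (not isolated)
Conditions: 9-BBN-H, THF, 25 °C; then 5, Pd(dppf)Cl2 (5 mol %), AsPh3, Cs2CO3, DMF–H2O, 25 °C
Reagents that add atoms: none
Why: 9-BBN hydroborates only the monosubstituted alkene, and the B-alkyl Suzuki–Miyaura coupling joins the primary borane to the alkenyl iodide with retention of the E geometry, the vinylogous ester being inert to both.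

Step 8
Reactants: 14 (6R)-6-[(2S,5E)-1-[(tert-butyldiphenylsilyl)oxy]-6,10-dimethylundeca-5,9-dien-2-yl]-3-ethoxycyclohex-2-en-1-one
Product: 16 (4S)-4-[(2S,5E)-1-[(tert-butyldiphenylsilyl)oxy]-6,10-dimethylundeca-5,9-dien-2-yl]cyclohex-2-en-1-one, via allylic alcohol 15 (not isolated)
Conditions: i-Bu2AlH, CH2Cl2, −78 °C; then 1 M HCl, THF, 0 °C
Reagents that add atoms: none
Why: Stork–Danheiser transposition (1,2-reduction, then acid-promoted loss of water and ethanol) moves the carbonyl and turns the epimerisable C6 centre into the fixed C4 centre without touching its bonds.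

Step 9
Reactants: 16 (4S)-4-[(2S,5E)-1-[(tert-butyldiphenylsilyl)oxy]-6,10-dimethylundeca-5,9-dien-2-yl]cyclohex-2-en-1-one
Product: 17 (1R,5R,6R)-5-[(2S,5E)-1-[(tert-butyldiphenylsilyl)oxy]-6,10-dimethylundeca-5,9-dien-2-yl]-7-oxabicyclo[4.1.0]heptan-2-one
Conditions: 30% H2O2, NaOH (cat.), MeOH, 0 °C
Reagents that add atoms: hydrogen peroxide, OO
Why: Weitz–Scheffer nucleophilic epoxidation attacks only the enone, anti to the C4 substituent; the two new epoxide centres are lost again in step 10.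

Step 10
Reactants: 17 (1R,5R,6R)-5-[(2S,5E)-1-[(tert-butyldiphenylsilyl)oxy]-6,10-dimethylundeca-5,9-dien-2-yl]-7-oxabicyclo[4.1.0]heptan-2-one
Product: 19 (2E,3R)-3-[(2S,5E)-1-[(tert-butyldiphenylsilyl)oxy]-6,10-dimethylundeca-5,9-dien-2-yl]-2-[(propan-2-yloxy)methylidene]cyclopentan-1-one, via hydroxymethylene ketone 18 (not isolated)
Conditions: BF3·OEt2, CH2Cl2, −20 → 0 °C; NaHCO3 quench and solvent exchange; then i-PrI, K2CO3, acetone, 56 °C
Reagents that add atoms: 2-iodopropane, CC(C)I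
Why: Lewis-acid epoxy ketone rearrangement (House-type): BF3 opens the epoxide at the carbon remote from the carbonyl while the acyl carbon undergoes a concerted 1,2-shift, contracting the ring to the 2-formylcyclopentanone 18 without touching the side-chain-bearing stereocentre, and O-isopropylation (Johnson–Posvic) fixes it as the enol ether.

Step 11
Reactants: 19 (2E,3R)-3-[(2S,5E)-1-[(tert-butyldiphenylsilyl)oxy]-6,10-dimethylundeca-5,9-dien-2-yl]-2-[(propan-2-yloxy)methylidene]cyclopentan-1-one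
Product: 21 (5R)-5-[(2S,5E)-1-[(tert-butyldiphenylsilyl)oxy]-6,10-dimethylundeca-5,9-dien-2-yl]-2-(chloromethyl)cyclopent-1-ene-1-carbaldehyde, via chlorohydrin 20 (not isolated)
Conditions: ClCH2I, MeLi·LiBr, THF, −78 °C; then 1 M HCl, THF, −78 → 20 °C
Reagents that add atoms: chloroiodomethane, ClCI
Why: Chloromethyllithium made in the presence of the substrate adds 1,2 to the ketone, and acid then ionises the tertiary allylic alcohol and hydrolyses the enol ether (Stork–Danheiser-type transposition) to the tetrasubstituted enal; the chlorohydrin cannot close to an epoxide under acid.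

Step 12
Reactants: 21 (5R)-5-[(2S,5E)-1-[(tert-butyldiphenylsilyl)oxy]-6,10-dimethylundeca-5,9-dien-2-yl]-2-(chloromethyl)cyclopent-1-ene-1-carbaldehyde
Product: 22 [(3R)-3-[(2S,5E)-1-[(tert-butyldiphenylsilyl)oxy]-6,10-dimethylundeca-5,9-dien-2-yl]-2-formylcyclopent-1-en-1-yl]methyl acetate
Conditions: KOAc, 18-crown-6 (cat.), MeCN, 25 °C
Reagents that add atoms: potassium acetate, CC(=O)[O-].[K+]
Why: SN2 displacement of the primary allylic chloride by acetate installs the acetate without ever forming a free γ-hydroxy enal.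

Step 13
Reactants: 22 [(3R)-3-[(2S,5E)-1-[(tert-butyldiphenylsilyl)oxy]-6,10-dimethylundeca-5,9-dien-2-yl]-2-formylcyclopent-1-en-1-yl]methyl acetate
Product: 23 [(3R)-2-formyl-3-[(2S,5E)-1-hydroxy-6,10-dimethylundeca-5,9-dien-2-yl]cyclopent-1-en-1-yl]methyl acetate
Conditions: HF·pyridine, pyridine, THF, 0 → 25 °C
Reagents that add atoms: none
Why: Buffered fluoride desilylation removes the silyl ether and leaves the acetate, the enal and the alkenes untouched.

Step 14
Reactants: 23 [(3R)-2-formyl-3-[(2S,5E)-1-hydroxy-6,10-dimethylundeca-5,9-dien-2-yl]cyclopent-1-en-1-yl]methyl acetate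
Product: 24 [(3R)-2-formyl-3-[(2S,5E)-6,10-dimethyl-1-oxoundeca-5,9-dien-2-yl]cyclopent-1-en-1-yl]methyl acetate
Conditions: Dess–Martin periodinane, NaHCO3, CH2Cl2, 0 °C
Reagents that add atoms: none
Why: Dess–Martin oxidation under buffered, non-basic conditions gives the aldehyde without epimerising the new α-stereocentre, which was set in step 6.

**Compound list**

1 | 5-bromo-2-methylpent-2-ene | CC(C)=CCCBr | starting material
2 | lithium acetylide–ethylenediamine complex | [Li]C#C.NCCN | starting material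
3 | 6-methylhept-5-en-1-yne | CC(C)=CCCC#C | intermediate
4 | [(1E)-2,6-dimethylhepta-1,5-dien-1-yl]dimethylalane | C[Al](C)/C=C(\C)CCC=C(C)C | intermediate
5 | (1E)-1-iodo-2,6-dimethylhepta-1,5-diene | I/C=C(\C)CCC=C(C)C | intermediate
6 | (2E)-but-2-ene-1,4-diol | OC/C=C/CO | starting material
7 | (2E)-4-[(tert-butyldiphenylsilyl)oxy]but-2-en-1-ol | OC/C=C/CO[Si](c1ccccc1)(c1ccccc1)C(C)(C)C | intermediate
8 | (2E)-4-[(tert-butyldiphenylsilyl)oxy]but-2-en-1-yl methyl carbonate | COC(=O)OC/C=C/CO[Si](c1ccccc1)(c1ccccc1)C(C)(C)C | intermediate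
9 | cyclohexane-1,3-dione | O=C1CCCC(=O)C1 | starting material
10 | 3-ethoxycyclohex-2-en-1-one | CCOC1=CC(=O)CCC1 | intermediate
11 | lithium 5-ethoxycyclohexa-1,5-dien-1-olate | CCOC1=CC(O[Li])=CCC1 | intermediate
12 | (6R)-6-[(2S)-1-[(tert-butyldiphenylsilyl)oxy]but-3-en-2-yl]-3-ethoxycyclohex-2-en-1-one | CCOC1=CC(=O)[C@@H]([C@H](C=C)CO[Si](c2ccccc2)(c2ccccc2)C(C)(C)C)CC1 | intermediate
13 | 9-[(3S)-4-[(tert-butyldiphenylsilyl)oxy]-3-[(1R)-4-ethoxy-2-oxocyclohex-3-en-1-yl]butyl]-9-borabicyclo[3.3.1]nonane | CCOC1=CC(=O)[C@@H]([C@H](CCB2C3CCCC2CCC3)CO[Si](c2ccccc2)(c2ccccc2)C(C)(C)C)CC1 | intermediate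
14 | (6R)-6-[(2S,5E)-1-[(tert-butyldiphenylsilyl)oxy]-6,10-dimethylundeca-5,9-dien-2-yl]-3-ethoxycyclohex-2-en-1-one | CCOC1=CC(=O)[C@@H]([C@H](CC/C=C(\C)CCC=C(C)C)CO[Si](c2ccccc2)(c2ccccc2)C(C)(C)C)CC1 | intermediate
15 | (6R)-6-[(2S,5E)-1-[(tert-butyldiphenylsilyl)oxy]-6,10-dimethylundeca-5,9-dien-2-yl]-3-ethoxycyclohex-2-en-1-ol (both C1 epimers) | CCOC1=CC(O)[C@@H]([C@H](CC/C=C(\C)CCC=C(C)C)CO[Si](c2ccccc2)(c2ccccc2)C(C)(C)C)CC1 | intermediate
16 | (4S)-4-[(2S,5E)-1-[(tert-butyldiphenylsilyl)oxy]-6,10-dimethylundeca-5,9-dien-2-yl]cyclohex-2-en-1-one | O=C1C=C[C@@H]([C@H](CC/C=C(\C)CCC=C(C)C)CO[Si](c2ccccc2)(c2ccccc2)C(C)(C)C)CC1 | intermediate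
17 | (1R,5R,6R)-5-[(2S,5E)-1-[(tert-butyldiphenylsilyl)oxy]-6,10-dimethylundeca-5,9-dien-2-yl]-7-oxabicyclo[4.1.0]heptan-2-one | O=C1[C@@H]2O[C@@H]2[C@@H]([C@H](CC/C=C(\C)CCC=C(C)C)CO[Si](c3ccccc3)(c3ccccc3)C(C)(C)C)CC1 | intermediate
18 | (3R)-3-[(2S,5E)-1-[(tert-butyldiphenylsilyl)oxy]-6,10-dimethylundeca-5,9-dien-2-yl]-2-(hydroxymethylidene)cyclopentan-1-one (enol form of the 2-formyl ketone) | O=C1CC[C@H]([C@H](CC/C=C(\C)CCC=C(C)C)CO[Si](c2ccccc2)(c2ccccc2)C(C)(C)C)C1=CO | intermediate
19 | (2E,3R)-3-[(2S,5E)-1-[(tert-butyldiphenylsilyl)oxy]-6,10-dimethylundeca-5,9-dien-2-yl]-2-[(propan-2-yloxy)methylidene]cyclopentan-1-one | O=C1CC[C@H]([C@H](CC/C=C(\C)CCC=C(C)C)CO[Si](c2ccccc2)(c2ccccc2)C(C)(C)C)/C1=C\OC(C)C | intermediate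
20 | (2E,3R)-1-(chloromethyl)-3-[(2S,5E)-1-[(tert-butyldiphenylsilyl)oxy]-6,10-dimethylundeca-5,9-dien-2-yl]-2-[(propan-2-yloxy)methylidene]cyclopentan-1-ol (both C1 epimers) | OC1(CCl)CC[C@H]([C@H](CC/C=C(\C)CCC=C(C)C)CO[Si](c2ccccc2)(c2ccccc2)C(C)(C)C)/C1=C\OC(C)C | intermediate
21 | (5R)-5-[(2S,5E)-1-[(tert-butyldiphenylsilyl)oxy]-6,10-dimethylundeca-5,9-dien-2-yl]-2-(chloromethyl)cyclopent-1-ene-1-carbaldehyde | ClCC1=C(C=O)[C@@H]([C@H](CC/C=C(\C)CCC=C(C)C)CO[Si](c2ccccc2)(c2ccccc2)C(C)(C)C)CC1 | intermediate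
22 | [(3R)-3-[(2S,5E)-1-[(tert-butyldiphenylsilyl)oxy]-6,10-dimethylundeca-5,9-dien-2-yl]-2-formylcyclopent-1-en-1-yl]methyl acetate | CC(=O)OCC1=C(C=O)[C@@H]([C@H](CC/C=C(\C)CCC=C(C)C)CO[Si](c2ccccc2)(c2ccccc2)C(C)(C)C)CC1 | intermediate
23 | [(3R)-2-formyl-3-[(2S,5E)-1-hydroxy-6,10-dimethylundeca-5,9-dien-2-yl]cyclopent-1-en-1-yl]methyl acetate | CC(=O)OCC1=C(C=O)[C@@H]([C@H](CC/C=C(\C)CCC=C(C)C)CO)CC1 | intermediate
24 | [(3R)-2-formyl-3-[(2S,5E)-6,10-dimethyl-1-oxoundeca-5,9-dien-2-yl]cyclopent-1-en-1-yl]methyl acetate | CC(=O)OCC1=C(C=O)[C@@H]([C@@H](C=O)CC/C=C(\C)CCC=C(C)C)CC1 | target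

**Step count and risks**

Total step count: 14. Longest linear sequence: 11 steps (6 → 7 → 8 → 12 → 14 → 16 → 17 → 19 → 21 → 22 → 23 → 24, that is steps 3, 4 and 6 to 14).

The three steps most likely to fail:

Step 6 (the proposed new method). The vinylogous-ester enolate may react sluggishly, give linear product, or give a poor C6 ratio. Only the allylic centre is reliably set by the catalyst; the relative configuration at C6 is an expectation, not a precedent. The fallback uses known chemistry, sets out from 8 and comes back at 16. Carbonate 8 undergoes the established allylic alkylation of a β-keto ester (methyl 3-oxobutanoate, [Ir(cod)Cl]2 and the same phosphoramidite) to give methyl (3S)-2-acetyl-3-{[(tert-butyldiphenylsilyl)oxy]methyl}pent-4-enoate F1. NaOMe in MeOH removes the acetyl group (retro-Claisen) to give methyl (3R)-3-{[(tert-butyldiphenylsilyl)oxy]methyl}pent-4-enoate F2. 9-BBN hydroboration and Suzuki coupling with 5 (Pd(dppf)Cl2, K3PO4) give methyl (3S,6E)-3-{[(tert-butyldiphenylsilyl)oxy]methyl}-7,11-dimethyldodeca-6,10-dienoate F3. i-Bu2AlH at −78 °C gives (3S,6E)-3-{[(tert-butyldiphenylsilyl)oxy]methyl}-7,11-dimethyldodeca-6,10-dienal F4. A diarylprolinol silyl ether-catalysed Michael addition to but-3-en-2-one then sets the future ring stereocentre under catalyst control and gives (2R,3S,6E)-3-{[(tert-butyldiphenylsilyl)oxy]methyl}-7,11-dimethyl-2-(3-oxobutyl)dodeca-6,10-dienal F5. Intramolecular aldol condensation (LiOH, i-PrOH) closes the six-membered ring and returns to 16.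

Step 10 (ring contraction). A 1,2-hydride shift to the 1,2-diketone, or capture of the developing cation by the C5′ alkene of the side chain, could compete with the acyl shift. The fallback changes the contraction to an oxidative semipinacol shift; it sets out from 14 and comes back at 18. Compound 14 is reduced as in step 8 but worked up with aqueous KNaC4H4O6, so that 15 is isolated. PhI(OCOCF3)2 with 2,6-di-tert-butylpyridine in CH2Cl2 at −78 °C attacks the enol ether at C2 (chemoselective over the isolated alkenes). Loss of iodobenzene is then assisted by the 1,2-shift of C6 from the carbinol carbon to C2, which gives (5R)-5-[(2S,5E)-1-[(tert-butyldiphenylsilyl)oxy]-6,10-dimethylundeca-5,9-dien-2-yl]-2-ethoxycyclopent-1-ene-1-carbaldehyde F6. 1 M HCl in THF hydrolyses this vinylogous ester to 18, which is alkylated with 2-iodopropane as in step 10.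

Step 11 (chloromethyllithium addition and transposition). The carbenoid may decompose before it adds to the deactivated ketone, or the alkoxide may close to an epoxide on warming. The fallback sets out from 19 and comes back at 22. Dimethylsulfonium methylide (Me3SI, n-BuLi, THF, −10 °C, Corey–Chaykovsky) converts 19 into (4E,5R)-5-[(2S,5E)-1-[(tert-butyldiphenylsilyl)oxy]-6,10-dimethylundeca-5,9-dien-2-yl]-4-[(propan-2-yloxy)methylidene]-1-oxaspiro[2.4]heptane F7. AcCl in CH2Cl2 at −78 °C opens the epoxide by O-acylation, so the acetate ends on the CH2 group and the tertiary allylic cation is an alkoxy-stabilised oxocarbenium ion. Aqueous NaHCO3 hydrolyses it to the aldehyde, giving 22 directly.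

**Further compounds**

F1 | step 6 | methyl (3S)-2-acetyl-3-{[(tert-butyldiphenylsilyl)oxy]methyl}pent-4-enoate (both C2 epimers) | COC(=O)C(C(C)=O)[C@H](C=C)CO[Si](c1ccccc1)(c1ccccc1)C(C)(C)C
F2 | step 6 | methyl (3R)-3-{[(tert-butyldiphenylsilyl)oxy]methyl}pent-4-enoate | COC(=O)C[C@H](C=C)CO[Si](c1ccccc1)(c1ccccc1)C(C)(C)C
F3 | step 6 | methyl (3S,6E)-3-{[(tert-butyldiphenylsilyl)oxy]methyl}-7,11-dimethyldodeca-6,10-dienoate | COC(=O)C[C@H](CC/C=C(\C)CCC=C(C)C)CO[Si](c1ccccc1)(c1ccccc1)C(C)(C)C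
F4 | step 6 | (3S,6E)-3-{[(tert-butyldiphenylsilyl)oxy]methyl}-7,11-dimethyldodeca-6,10-dienal | O=CC[C@H](CC/C=C(\C)CCC=C(C)C)CO[Si](c1ccccc1)(c1ccccc1)C(C)(C)C
F5 | step 6 | (2R,3S,6E)-3-{[(tert-butyldiphenylsilyl)oxy]methyl}-7,11-dimethyl-2-(3-oxobutyl)dodeca-6,10-dienal | O=C[C@H](CCC(C)=O)[C@H](CC/C=C(\C)CCC=C(C)C)CO[Si](c1ccccc1)(c1ccccc1)C(C)(C)C
F6 | step 10 | (5R)-5-[(2S,5E)-1-[(tert-butyldiphenylsilyl)oxy]-6,10-dimethylundeca-5,9-dien-2-yl]-2-ethoxycyclopent-1-ene-1-carbaldehyde | CCOC1=C(C=O)[C@@H]([C@H](CC/C=C(\C)CCC=C(C)C)CO[Si](c2ccccc2)(c2ccccc2)C(C)(C)C)CC1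
F7 | step 11 | (4E,5R)-5-[(2S,5E)-1-[(tert-butyldiphenylsilyl)oxy]-6,10-dimethylundeca-5,9-dien-2-yl]-4-[(propan-2-yloxy)methylidene]-1-oxaspiro[2.4]heptane (both spiro-carbon epimers) | C1OC12CC[C@H]([C@H](CC/C=C(\C)CCC=C(C)C)CO[Si](c3ccccc3)(c3ccccc3)C(C)(C)C)/C2=C\OC(C)C
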